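**Strategy.** Everything rests on building the benzene ring last, onto an enantiopure dihydropyran made from (S)-linalool. In one operation a methoxycarbene complex of zerovalent chromium, a terminal alkyne and one CO ligand are joined, forming C7–C8, C5–C6 and C4a–C5. The step exploits the para C5 and C8 oxygens of the benzene ring fused to the pyran ring at C4a–C8a, with the acyl carbon on C6 beside the C5 hydroxyl and hydrogen on C7. The precursor is a 3,4-dihydro-2H-pyran with the C2 stereocentre in place, a C4 silyloxy group as latent C3=C4 double bond, and the Cr(CO)5 methoxycarbene on its enol-ether carbon (pyran C6, later C8a).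

Key step: step 10

Remark on the chemistry: the carbinol carbons of 6 and 22 and C4 of 10–12, 14–16, 18 and 19 arise as epimer mixtures that are destroyed later, so their SMILES leave these centres undefined; CO ligands are written Cr=C=O and the η6 bond of 18 is not drawn.

Step 1
Reactants: 1 (S)-(+)-linalool, (3S)-3,7-dimethylocta-1,6-dien-3-ol
Product: 3 (3S)-3,7-dimethyloct-6-ene-1,3-diol, via B-alkyl-9-BBN adduct 2 (not isolated)
Conditions: 9-BBN (2.2 equiv), THF, 0 °C → rt; then NaOH, H2O2, 0 °C → rt
Reagents that add atoms: hydrogen peroxide, OO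
Why: Hydroboration–oxidation: the bulky dialkylborane adds only to the monosubstituted vinyl group, boron at the terminal carbon, and leaves the trisubstituted alkene and the bonds of the stereocentre untouched, so the (S) centre is carried over unchanged.

Step 2
Reactants: 3 (3S)-3,7-dimethyloct-6-ene-1,3-diol
Product: 4 (3S)-3,7-dimethyloctane-1,3,7-triol
Conditions: Co(acac)2 (20 mol %), PhSiH3, O2 (1 atm), THF, rt
Reagents that add atoms: dioxygen, O=O
Why: Mukaiyama hydration: hydrogen-atom transfer from a cobalt hydride to the trisubstituted alkene gives the tertiary radical, which is trapped by O2 and reduced to the tertiary alcohol, and because no carbocation is involved the C3 hydroxyl cannot close a tetrahydropyran onto C7.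

Step 3
Reactants: 4 (3S)-3,7-dimethyloctane-1,3,7-triol
Product: 5 (3S)-3,7-dihydroxy-3,7-dimethyloctanal
Conditions: TEMPO (10 mol %), PhI(OAc)2 (1.1 equiv), CH2Cl2, rt
Reagents that add atoms: none
Why: Oxoammonium (TEMPO) oxidation with PhI(OAc)2 as terminal oxidant is selective for the primary alcohol, tertiary alcohols cannot be oxidised, and the water-free medium stops at the aldehyde.

Step 4
Reactants: 5 (3S)-3,7-dihydroxy-3,7-dimethyloctanal
Product: 6 (5S)-5,9-dimethyldec-1-yne-3,5,9-triol (C3 epimers)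
Conditions: HC≡CMgBr (3.5 equiv), THF, −78 → 0 °C; aq. NH4Cl
Reagents that add atoms: ethynylmagnesium bromide, C#C[Mg]Br
Why: Grignard 1,2-addition of the acetylide to the aldehyde after two equivalents have deprotonated the hydroxyls, the low temperature suppressing retro-aldol cleavage of the magnesium aldolate; the new carbinol centre forms without control and is removed by oxidation in step 5.

Step 5
Reactants: 6 (5S)-5,9-dimethyldec-1-yne-3,5,9-triol
Product: 7 (5S)-5,9-dihydroxy-5,9-dimethyldec-1-yn-3-one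
Conditions: MnO2 (activated, excess), CH2Cl2, rt
Reagents that add atoms: none
Why: MnO2 oxidation is selective for the activated propargylic alcohol and cannot touch the two tertiary alcohols.

Step 6
Reactants: 7 (5S)-5,9-dihydroxy-5,9-dimethyldec-1-yn-3-one
Product: 9 (2S)-2-(4-hydroxy-4-methylpentyl)-2-methyl-2,3-dihydro-4H-pyran-4-one, via enaminone 8 (not isolated)
Conditions: Et2NH (1.2 equiv), CH2Cl2, 0 °C → rt; then TFA (2 equiv), 0 °C → rt
Reagents that add atoms: none
Why: Conjugate addition of the secondary amine to the terminal ynone gives the enaminone, and acid then drives a 6-endo-trig oxa-Michael addition–elimination by the C5 hydroxyl with loss of Et2NH, the same reaction type as the acid closure of β-hydroxy β'-alkoxy enones to 2,3-dihydro-4H-pyran-4-ones; the oxygen on the stereocentre is the nucleophile, so the configuration is retained.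

Step 7
Reactants: 9 (2S)-2-(4-hydroxy-4-methylpentyl)-2-methyl-2,3-dihydro-4H-pyran-4-one
Product: 10 (2S)-2-(4-hydroxy-4-methylpentyl)-2-methyl-3,4-dihydro-2H-pyran-4-ol (C4 epimers)
Conditions: NaBH4, CeCl3·7H2O, MeOH, −78 °C; NaHCO3 work-up
Reagents that add atoms: none
Why: Luche reduction: the cerium-modified borohydride reduces the vinylogous ester carbonyl 1,2 without touching the enol ether, and the C4 configuration need not be controlled because C4 becomes sp2 in step 11.

Step 8
Reactants: 10 (2S)-2-(4-hydroxy-4-methylpentyl)-2-methyl-3,4-dihydro-2H-pyran-4-ol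
Product: 12 (2S)-2-methyl-2-[4-methyl-4-(triethylsilyloxy)pentyl]-4-(triisopropylsilyloxy)-3,4-dihydro-2H-pyran, via mono-TIPS ether 11 (not isolated)
Conditions: TIPSOTf (1.1 equiv), 2,6-lutidine, CH2Cl2, 0 °C; then TESOTf (1.5 equiv), 0 °C
Reagents that add atoms: triisopropylsilyl triflate, CC(C)[Si](OS(=O)(=O)C(F)(F)F)(C(C)C)C(C)C; triethylsilyl triflate, CC[Si](CC)(CC)OS(=O)(=O)C(F)(F)F
Why: Silyl triflate silylation: TIPSOTf reacts only with the secondary allylic hydroxyl and TESOTf then caps the tertiary one; O4 carries TIPS because it has no Si–CH3 group that t-BuLi could deprotonate in step 9, and the side-chain hydroxyl is protected only now, when it is the sole tertiary hydroxyl.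

Step 9
Reactants: 12 (2S)-2-methyl-2-[4-methyl-4-(triethylsilyloxy)pentyl]-4-(triisopropylsilyloxy)-3,4-dihydro-2H-pyran; 13 chromium hexacarbonyl, Cr(CO)6
Product: 16 pentacarbonyl{methoxy[(2S)-2-methyl-2-[4-methyl-4-(triethylsilyloxy)pentyl]-4-(triisopropylsilyloxy)-3,4-dihydro-2H-pyran-6-yl]methylidene}chromium, via 6-lithio dihydropyran 14 (not isolated), via lithium acylchromate 15 (not isolated)
Conditions: t-BuLi (1.6 equiv), THF, −78 → 0 °C; Cr(CO)6, Et2O/THF, −78 °C → rt; then MeOTf, CH2Cl2, 0 °C
Reagents that add atoms: methyl trifluoromethanesulfonate, COS(=O)(=O)C(F)(F)F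
Why: Vinylic lithiation at C6 beside the ring oxygen (as with silylated glycals), addition of the vinyllithium to a CO ligand of Cr(CO)6 and O-methylation of the acylchromate with the hard electrophile MeOTf is the standard three-stage synthesis of alkoxycarbene complexes of zerovalent chromium.

Step 10
Reactants: 16 pentacarbonyl[methoxy(dihydropyranyl)carbene]chromium as named in step 9; 17 3,3-diethoxyprop-1-yne
Product: 19 (2S)-6-(diethoxymethyl)-8-methoxy-2-methyl-2-[4-methyl-4-(triethylsilyloxy)pentyl]-4-(triisopropylsilyloxy)chroman-5-ol, via tricarbonylchromium arene complex 18 (not isolated)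
Conditions: 17 (2 equiv), THF (0.05 M), 55 °C, argon; then air, Et2O, rt
Reagents that add atoms: none
Why: Thermal loss of one CO from the zerovalent chromium carbene 16 opens a site for the alkyne, which inserts into the Cr=C bond to give a vinylcarbene; CO insertion then gives a chromium-bound dienylketene, whose 6π electrocyclisation and enolisation deliver the phenol as its Cr(CO)3 complex 18, released by air. This is a Dötz benzannulation, and its closest relatives are the reactions of cyclic 2-alkoxyvinyl (dihydropyranyl, glycal-derived) methoxycarbene complexes of chromium with terminal alkynes, which give 5-hydroxy-8-methoxychromans. The benzene ring closes by disrotatory 6π electrocyclisation between the ketene carbon (C5) and the pyran β-carbon (C4a) after the two insertions have made C7–C8 and C5–C6; the carbene carbon becomes C8 with its methoxy group and the enol-ether carbons become C8a and C4a. No stereocentre is created: C2 is remote and untouched and C4 stays an epimer mixture. The step needs regioselective alkyne insertion, which the terminal alkyne secures sterically, since its unsubstituted carbon bonds to the carbene carbon and the acetal-bearing carbon therefore ends at C6 beside the CO-derived C5, with hydrogen at C7. Selectivity for the phenol over five-membered-ring products is secured by the alkenyl (not aryl) carbene and the coordinating solvent.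

Step 11
Reactants: 19 (2S)-6-(diethoxymethyl)-8-methoxy-2-methyl-2-[4-methyl-4-(triethylsilyloxy)pentyl]-4-(triisopropylsilyloxy)chroman-5-ol
Product: 21 (2S)-5-hydroxy-2-(4-hydroxy-4-methylpentyl)-8-methoxy-2-methyl-2H-chromene-6-carbaldehyde, via chromene acetal 20 (not isolated)
Conditions: CSA (0.2 equiv), CH2Cl2, 0 °C → rt; then 1 M HCl/THF, rt
Reagents that add atoms: water, O
Why: Acid-catalysed E1 elimination: the C4–O bond ionises easily while the ring is still electron-rich because the benzylic cation is flanked by the C5 hydroxyl and the ring oxygen on C8a (ortho-quinone-methide-type stabilisation), loss of a C3 proton gives the C3=C4 bond, and aqueous acid then hydrolyses the acetal and the tertiary triethylsilyl ether under conditions that do not dehydrate a tertiary aliphatic alcohol.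

Step 12
Reactants: 21 (2S)-5-hydroxy-2-(4-hydroxy-4-methylpentyl)-8-methoxy-2-methyl-2H-chromene-6-carbaldehyde
Product: 22 (2S)-6-(1-hydroxyethyl)-2-(4-hydroxy-4-methylpentyl)-8-methoxy-2-methyl-2H-chromen-5-ol (carbinol epimers)
Conditions: MeMgBr (4 equiv), THF, −78 → 0 °C; aq. NH4Cl
Reagents that add atoms: methylmagnesium bromide, C[Mg]Br
Why: Grignard addition to the aldehyde, two further equivalents being consumed by the phenol and the tertiary alcohol; the new carbinol centre is uncontrolled and is oxidised in step 13.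

Step 13
Reactants: 22 (2S)-6-(1-hydroxyethyl)-2-(4-hydroxy-4-methylpentyl)-8-methoxy-2-methyl-2H-chromen-5-ol
Product: 23 1-[(2S)-5-hydroxy-2-(4-hydroxy-4-methylpentyl)-8-methoxy-2-methyl-2H-chromen-6-yl]ethan-1-one
Conditions: MnO2 (activated, excess), CH2Cl2, rt
Reagents that add atoms: none
Why: MnO2 oxidises the benzylic secondary alcohol to the hydrogen-bonded ortho-hydroxy aryl ketone and leaves the tertiary alcohol, the chromene and the 4-methoxyphenol alone.

Step 14
Reactants: 23 1-[(2S)-5-hydroxy-2-(4-hydroxy-4-methylpentyl)-8-methoxy-2-methyl-2H-chromen-6-yl]ethan-1-one; 24 4-hydroxybenzaldehyde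
Product: 25 (2E)-1-[(2S)-5-hydroxy-2-(4-hydroxy-4-methylpentyl)-8-methoxy-2-methyl-2H-chromen-6-yl]-3-(4-hydroxyphenyl)prop-2-en-1-one
Conditions: 24 (1.5 equiv), KOH (50% aq., excess), EtOH, argon, rt; then 1 M HCl to pH 4, 0 °C
Reagents that add atoms: none
Why: Claisen–Schmidt condensation: the ketone enolate adds to the aldehyde and E1cB loss of hydroxide gives the conjugated (E)-enone as the thermodynamic isomer; excess KOH keeps the acidic hydroxyls ionised, and this condensation is established for unprotected 4-hydroxybenzaldehyde.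

Step 15
Reactants: 25 (2E)-1-[(2S)-5-hydroxy-2-(4-hydroxy-4-methylpentyl)-8-methoxy-2-methyl-2H-chromen-6-yl]-3-(4-hydroxyphenyl)prop-2-en-1-one
Product: 27 (2E)-1-[(2S)-5,8-dihydroxy-2-(4-hydroxy-4-methylpentyl)-2-methyl-2H-chromen-6-yl]-3-(4-hydroxyphenyl)prop-2-en-1-one (CNP0322520.1), via acylquinone 26 (not isolated)
Conditions: (NH4)2Ce(NO3)6 (2.2 equiv), MeCN/H2O, 0 °C; then Na2S2O4, EtOAc/H2O, rt
Reagents that add atoms: water, O
Why: Oxidative demethylation: two one-electron oxidations of the 4-methoxyphenol by (NH4)2Ce(NO3)6 and attack of water at C8 expel methanol to give the para-quinone, which should be much faster than oxidation of the enone-deactivated B-ring phenol, and Na2S2O4 reduces the quinone at once to the hydroquinone without touching the enone.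

**Compound list**

1 | (S)-(+)-linalool, (3S)-3,7-dimethylocta-1,6-dien-3-ol | C=C[C@@](C)(O)CCC=C(C)C | starting material
2 | B-[(3R)-3-hydroxy-3,7-dimethyloct-6-en-1-yl]-9-borabicyclo[3.3.1]nonane | CC(C)=CCC[C@](C)(O)CCB1C2CCCC1CCC2 | intermediate
3 | (3S)-3,7-dimethyloct-6-ene-1,3-diol | OCC[C@@](C)(O)CCC=C(C)C | intermediate
4 | (3S)-3,7-dimethyloctane-1,3,7-triol | OCC[C@@](C)(O)CCCC(C)(C)O | intermediate
5 | (3S)-3,7-dihydroxy-3,7-dimethyloctanal | O=CC[C@@](C)(O)CCCC(C)(C)O | intermediate
6 | (5S)-5,9-dimethyldec-1-yne-3,5,9-triol (C3 epimers) | C#CC(O)C[C@@](C)(O)CCCC(C)(C)O | intermediate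
7 | (5S)-5,9-dihydroxy-5,9-dimethyldec-1-yn-3-one | C#CC(=O)C[C@@](C)(O)CCCC(C)(C)O | intermediate
8 | (1E,5S)-1-(diethylamino)-5,9-dihydroxy-5,9-dimethyldec-1-en-3-one | CCN(CC)/C=C/C(=O)C[C@@](C)(O)CCCC(C)(C)O | intermediate
9 | (2S)-2-(4-hydroxy-4-methylpentyl)-2-methyl-2,3-dihydro-4H-pyran-4-one | O=C1C=CO[C@@](C)(CCCC(C)(C)O)C1 | intermediate
10 | (2S)-2-(4-hydroxy-4-methylpentyl)-2-methyl-3,4-dihydro-2H-pyran-4-ol (C4 epimers) | OC1C=CO[C@@](C)(CCCC(C)(C)O)C1 | intermediate
11 | 2-methyl-5-[(2S)-2-methyl-4-(triisopropylsilyloxy)-3,4-dihydro-2H-pyran-2-yl]pentan-2-ol | CC(C)[Si](OC1C=CO[C@@](C)(CCCC(C)(C)O)C1)(C(C)C)C(C)C | intermediate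
12 | (2S)-2-methyl-2-[4-methyl-4-(triethylsilyloxy)pentyl]-4-(triisopropylsilyloxy)-3,4-dihydro-2H-pyran | CC[Si](CC)(CC)OC(C)(C)CCC[C@@]1(C)CC(O[Si](C(C)C)(C(C)C)C(C)C)C=CO1 | intermediate
13 | chromium hexacarbonyl | O=C=[Cr](=C=O)(=C=O)(=C=O)(=C=O)=C=O | starting material
14 | 6-lithio derivative of 12 | [Li]C1=CC(O[Si](C(C)C)(C(C)C)C(C)C)C[C@](C)(CCCC(C)(C)O[Si](CC)(CC)CC)O1 | intermediate
15 | lithium pentacarbonyl(dihydropyranylcarbonyl)chromate | [Li+].[O-]C(=[Cr](=C=O)(=C=O)(=C=O)(=C=O)=C=O)C1=CC(O[Si](C(C)C)(C(C)C)C(C)C)C[C@](C)(CCCC(C)(C)O[Si](CC)(CC)CC)O1 | intermediate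
16 | pentacarbonyl{methoxy[(2S)-2-methyl-2-[4-methyl-4-(triethylsilyloxy)pentyl]-4-(triisopropylsilyloxy)-3,4-dihydro-2H-pyran-6-yl]methylidene}chromium | COC(=[Cr](=C=O)(=C=O)(=C=O)(=C=O)=C=O)C1=CC(O[Si](C(C)C)(C(C)C)C(C)C)C[C@](C)(CCCC(C)(C)O[Si](CC)(CC)CC)O1 | intermediate
17 | 3,3-diethoxyprop-1-yne | C#CC(OCC)OCC | starting material
18 | tricarbonyl(η6-arene)chromium complex of 19 (Cr on the new benzene ring) | CC[Si](CC)(CC)OC(C)(C)CCC[C@@]1(C)CC(O[Si](C(C)C)(C(C)C)C(C)C)c2c(O)c(C(OCC)OCC)cc(OC)c2O1.[Cr](=C=O)(=C=O)=C=O | intermediate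
19 | (2S)-6-(diethoxymethyl)-8-methoxy-2-methyl-2-[4-methyl-4-(triethylsilyloxy)pentyl]-4-(triisopropylsilyloxy)chroman-5-ol | CC[Si](CC)(CC)OC(C)(C)CCC[C@@]1(C)CC(O[Si](C(C)C)(C(C)C)C(C)C)c2c(O)c(C(OCC)OCC)cc(OC)c2O1 | intermediate
20 | (2S)-6-(diethoxymethyl)-8-methoxy-2-methyl-2-[4-methyl-4-(triethylsilyloxy)pentyl]-2H-chromen-5-ol | CC[Si](CC)(CC)OC(C)(C)CCC[C@@]1(C)C=Cc2c(O)c(C(OCC)OCC)cc(OC)c2O1 | intermediate
21 | (2S)-5-hydroxy-2-(4-hydroxy-4-methylpentyl)-8-methoxy-2-methyl-2H-chromene-6-carbaldehyde | CC(C)(O)CCC[C@@]1(C)C=Cc2c(O)c(C=O)cc(OC)c2O1 | intermediate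
22 | (2S)-6-(1-hydroxyethyl)-2-(4-hydroxy-4-methylpentyl)-8-methoxy-2-methyl-2H-chromen-5-ol (carbinol epimers) | CC(C)(O)CCC[C@@]1(C)C=Cc2c(O)c(C(C)O)cc(OC)c2O1 | intermediate
23 | 1-[(2S)-5-hydroxy-2-(4-hydroxy-4-methylpentyl)-8-methoxy-2-methyl-2H-chromen-6-yl]ethan-1-one | CC(C)(O)CCC[C@@]1(C)C=Cc2c(O)c(C(C)=O)cc(OC)c2O1 | intermediate
24 | 4-hydroxybenzaldehyde | O=Cc1ccc(O)cc1 | starting material
25 | (2E)-1-[(2S)-5-hydroxy-2-(4-hydroxy-4-methylpentyl)-8-methoxy-2-methyl-2H-chromen-6-yl]-3-(4-hydroxyphenyl)prop-2-en-1-one | CC(C)(O)CCC[C@@]1(C)C=Cc2c(O)c(C(=O)/C=C/c3ccc(O)cc3)cc(OC)c2O1 | intermediate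
26 | (2S)-2-(4-hydroxy-4-methylpentyl)-6-[(2E)-3-(4-hydroxyphenyl)prop-2-enoyl]-2-methyl-2H-chromene-5,8-dione | CC(C)(O)CCC[C@@]1(C)C=CC2=C(O1)C(=O)C=C(C(=O)/C=C/c3ccc(O)cc3)C2=O | intermediate
27 | (2E)-1-[(2S)-5,8-dihydroxy-2-(4-hydroxy-4-methylpentyl)-2-methyl-2H-chromen-6-yl]-3-(4-hydroxyphenyl)prop-2-en-1-one | CC(C)(O)CCC[C@@]1(C)C=Cc2c(O)c(C(=O)/C=C/c3ccc(O)cc3)cc(O)c2O1 | target

**Step count.** Total: 15 steps. Longest linear sequence: 15 steps (1 → 27); 13, 17 and 24 are bought and enter directly.

**Steps most likely to fail**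

Step 10. The chromium-bound dienylketene may close slowly onto C4a, which sits next to the bulky silyloxy-bearing C4, and divert to cyclobutenone or furan products. The acetal oxygens may also coordinate chromium and ionise, eroding regiocontrol and consuming the alkyne. The fallback brings in the C6 carbon at the alcohol oxidation level with a non-ionisable propargylic silyl ether and adjusts the oxidation state afterwards. It sets out from 16: heating with tert-butyldimethyl(prop-2-yn-1-yloxy)silane in THF at 55 °C should give the tricarbonylchromium arene complex F1 and, after air, the 6-(silyloxymethyl) phenol F2. TBAF in THF should then free the tetraol F3. Catalytic CSA in CH2Cl2 at rt should dehydrate only the doubly oxygen-activated secondary benzylic alcohol at C4, giving the chromene diol F4. MnO2 in CH2Cl2 should oxidise the remaining benzylic alcohol, and the route is rejoined at 21.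

Step 11. Heterolysis of the hindered C4–O silyl ether may be too slow, so that acetal hydrolysis comes first and elimination stalls on the deactivated formyl arene; the chromene could also rehydrate in the aqueous stage. The fallback separates desilylation from elimination and changes the leaving group from silanol to water. From 19, TBAF in THF should give the 4-hydroxychroman triol acetal F5. Its unhindered 4-hydroxyl, flanked by the C5 phenol, should leave under catalytic CSA in dry CH2Cl2, and wet acid then hydrolyses the acetal; the route is rejoined at 21.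

Step 15. One-electron oxidation may spill over to the electron-rich chromene double bond or the free B-ring phenol, and nucleophiles may add to the acylquinone at C7 before it is reduced. The fallback moves the oxidative demethylation to the simpler acetophenone, before the styryl unit and the B-ring phenol exist. From 23, (NH4)2Ce(NO3)6 in MeCN/H2O at 0 °C should give the acetylquinone F6, reduced in the same flask by Na2S2O4 to the 5,8-dihydroxy acetophenone F7. Claisen–Schmidt condensation of F7 with 24 (KOH, degassed EtOH/H2O, argon, Na2S2O4 as oxygen scavenger) should then give 27 directly.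

**Further compounds**

F1 | step 10 | tricarbonyl(η6-arene)chromium complex of F2 | CC[Si](CC)(CC)OC(C)(C)CCC[C@@]1(C)CC(O[Si](C(C)C)(C(C)C)C(C)C)c2c(O)c(CO[Si](C)(C)C(C)(C)C)cc(OC)c2O1.[Cr](=C=O)(=C=O)=C=O
F2 | step 10 | (2S)-6-[(tert-butyldimethylsilyloxy)methyl]-8-methoxy-2-methyl-2-[4-methyl-4-(triethylsilyloxy)pentyl]-4-(triisopropylsilyloxy)chroman-5-ol | CC[Si](CC)(CC)OC(C)(C)CCC[C@@]1(C)CC(O[Si](C(C)C)(C(C)C)C(C)C)c2c(O)c(CO[Si](C)(C)C(C)(C)C)cc(OC)c2O1
F3 | step 10 | (2S)-6-(hydroxymethyl)-2-(4-hydroxy-4-methylpentyl)-8-methoxy-2-methylchroman-4,5-diol | CC(C)(O)CCC[C@@]1(C)CC(O)c2c(O)c(CO)cc(OC)c2O1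
F4 | step 10 | (2S)-6-(hydroxymethyl)-2-(4-hydroxy-4-methylpentyl)-8-methoxy-2-methyl-2H-chromen-5-ol | CC(C)(O)CCC[C@@]1(C)C=Cc2c(O)c(CO)cc(OC)c2O1
F5 | step 11 | (2S)-6-(diethoxymethyl)-2-(4-hydroxy-4-methylpentyl)-8-methoxy-2-methylchroman-4,5-diol | CC(C)(O)CCC[C@@]1(C)CC(O)c2c(O)c(C(OCC)OCC)cc(OC)c2O1
F6 | step 15 | (2S)-6-acetyl-2-(4-hydroxy-4-methylpentyl)-2-methyl-2H-chromene-5,8-dione | CC(C)(O)CCC[C@@]1(C)C=CC2=C(O1)C(=O)C=C(C(C)=O)C2=O
F7 | step 15 | 1-[(2S)-5,8-dihydroxy-2-(4-hydroxy-4-methylpentyl)-2-methyl-2H-chromen-6-yl]ethan-1-one | CC(C)(O)CCC[C@@]1(C)C=Cc2c(O)c(C(C)=O)cc(O)c2O1
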